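## Structural features

Agecorynin E is a flavanone. Benzo ring A (C4a to C8a) is fused to the dihydropyranone ring C (O1, C2, C3, C4), and the 4-hydroxy-3-methoxyphenyl ring B is attached to C2 by one C–C bond. Ring A carries three adjacent methoxy groups on C5, C6 and C7 and a single hydrogen on C8; the only free hydroxyl is the 4'-phenol of ring B. C2 is the only stereocentre (S, from the priority order O1 > C1' > C3 > H) and has no stereogenic neighbour, so the task is absolute control at one carbon. That carbon is fragile: it is benzylic, bound to O1, β to the C4 ketone and para-related to the 4'-oxygen. Base opens ring C by E1cB to the 2'-hydroxychalcone, and acid (or the phenoxide) can ionise C2–O1 toward a quinone methide; both paths racemise. The aryl methyl ethers, above all the one on C5 next to the carbonyl, do not tolerate strong Lewis acids. The real difficulty is therefore to carry an S-configured C2 through ring closure and through the last deprotection, not to build the skeleton. The key step exploits the fact that O1 and the methoxy groups on C5, C6 and C7 make ring A a 3,4,5-trimethoxyphenyl ether with a mirror plane through C8a and C6. Its two ortho carbons are equivalent, and each is ortho to O1 and to one methoxy group and para to another, so acylation at either one forms C4–C4a with the 5,6,7 pattern under very mild activation.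

## Logic of the disconnections

**14 from 13.** The bond removed is the carbonate C(=O)–O bond on the 4'-oxygen. The free phenol is what makes C2 labile, so it should appear last and under neutral conditions. The gain is that the para oxygen stays a weak donor throughout the route. The demand on the forward step is a reductive cleavage that stops before the C2–O1 bond or the C4 ketone is touched.

**13 from 11 (through 12).** The bond cut is C4–C4a. This is the cut that the mirror plane of ring A makes regiochemically trivial. It opens ring C and leaves an open-chain acid in which the stereocentre is already in place. The forward acylation must be faster than ionisation of the benzylic C–O bond; this is why the acid is activated mildly as 12 and why the 4'-oxygen carries an acceptor.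

**11 from 10.** The bond cut is the O–C(CH3)3 bond of the ester. The carboxyl group must be masked while the C–O bond at the stereocentre is made, and it must be unmasked without base, since base would cleave the aryl carbonate and could expel the β-aryloxy group. The forward step is an acidolysis in which the tert-butyl cation is intercepted before it can alkylate ring A.

**10 from 8 and 9.** The bond cut is C2–O1. This splits the molecule into a secondary benzylic alcohol and a symmetric commercial phenol of similar size. The forward step is a substitution with inversion. The priority order O > aryl > CH2 > H is the same in alcohol and ether, so 8 must be R to give S in 10. The step demands clean inversion with no ion-pair leakage and no dehydration; the carbonate on the ring helps against the first.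

**8 from 3 and 6.** The bond cut is C2–C3, an aldol retron. A catalytic enantioselective acetate addition to an aryl aldehyde creates the only stereocentre from achiral partners in one step. The forward step must deliver the nucleophile to the Re face of 3 and must not touch the carbonate.

**6 from 4, and 3 from 1 and 2.** The O–Si bond of 6 and the carbonate O–C(=O) bond of 3 are cut. Both lead to commercial materials in one step each. The silyl ketene acetal has to be made, so five operations precede the key step. The forward steps need only kinetic enolate O-silylation and phenol acylation in the presence of an aldehyde.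

## Other disconnections considered

**Alternative 1:** The cut removes all of ring A by breaking C8–C8a and C4a–C5. It leaves the enantiopure sulfinyl dihydropyranone A2 (rings B and C, with a phenylsulfinyl group on the future C4a) and the silyl ketene acetal diene A3 (C5 to C8 with their oxygen substituents). In the forward step the CH2 terminus of A3 (C8) adds to the β-carbon C8a of the sulfinyl enone and the ketene acetal carbon C5 closes onto C4a. Loss of the sulfinyl group as its sulfenic acid and of one methoxy group as the alcohol then aromatises the new ring and gives the 5-hydroxyflavanone A1.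
- In its favour: the oxygenation pattern is written by the polarity of the diene, no acidic or cationic chemistry takes place next to C2, and the stereocentre can be set early by a catalytic asymmetric hetero-Diels–Alder reaction of an aryl aldehyde.
- Against it here: A1 has a free, chelated 5-hydroxyl that must still be methylated with base, which invites E1cB opening of ring C. Its 4'-benzyl ether must be hydrogenolysed. A3 is a hydrolytically sensitive, non-commercial diene. A2 needs the dihydropyranone, a sulfenylation and an oxidation.
- Comparison: on mechanism it is the equal of the chosen plan, or slightly better, in keeping C2 away from acid during ring construction. On structure it solves a regiochemical problem that the mirror plane of ring A already solves in the chosen plan, and it ends one methyl group short. On step economy it is clearly longer, roughly ten steps against seven.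

**Alternative 2:** The cut breaks C3–C4 and O1–C2, so ring C is assembled from the salicylaldehyde A5 (ring A with O1 and C4) and 4-vinylguaiacol A6 (ring B with C2 and C3). In the forward step A5, a methyl orthoester and a chiral phosphoric acid would give a 4-methoxy ortho-quinone methide, which takes up the electron-rich styrene A6 in an inverse-demand [4+2] addition to the flavan A4. The C4 methyl ether must then be oxidised to the ketone.
- In its favour: it is very short (A5 is one formylation away from 9), it needs no protecting group, its regiochemistry is set by polarity, and both ring-C bonds form in one step.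
- Against it here: the configuration at C2 would rest on ion-pair control over an unprotected para-hydroxystyrene, which can react stepwise through a quinone-methide-like cation. A4 holds two acid-labile benzylic ethers (C2–O1 and C4–OMe) in the acid medium that forms them, so epimerisation is a standing risk. The C4 stereocentre is made only to be destroyed. Oxidising C4 beside a free phenol and two electron-rich rings, without running on to the flavone, is delicate. A6 also polymerises readily under acid.
- Comparison: on step economy this alternative is better than the chosen plan (about four steps against seven, no protecting groups). On mechanism both draw on the same electron-rich ring A. On structure and stereocontrol the chosen plan is safer: its stereocentre comes from a catalyst-controlled addition to a simple aldehyde, is transferred by SN2 and is guarded by a deactivating group.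

**Alternative 3:** The cut breaks O1–C8a and C4–C4a. Ring A arrives as the aryne released from the silyl triflate A8, and rings B and C come from the (S)-β-hydroxy ester A9. In the forward step a fluoride source unmasks the aryne and the C2 alkoxide adds at C8a, the carbon remote from the C5 methoxy group. The aryl anion formed at C4a, stabilised inductively by that methoxy group, attacks the ester and closes ring C to A7. Hydrogenolysis of the benzyl ether would finish the synthesis.
- In its favour: two bonds form in one step, the C2–O bond is never broken so the configuration is simply retained, no acid is used, and A9 is available by the same kind of aldol with a plain benzyl ether.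
- Against it here: secondary alkoxides are weaker aryne partners than phenoxides, and the β-alkoxy ester can undergo retro-aldol cleavage under basic fluoride. The aryl anion may be protonated before it reaches the ester, stopping at the open aryl ether. A7 must survive a basic medium that promotes E1cB opening. A8 takes about three steps from 9. The regiochemistry rests on an inductive bias, not on symmetry.
- Comparison: on longest linear sequence the alternative is better (about four steps from 1 against six). On total steps the two are about equal once the branch to A8 is counted. On mechanism it is equal or better in needing no substitution at C2, and worse in exposing the product to base. On structure the same C4–C4a bond is made, but from an anion, and the chosen plan needs no specially prepared ring-A reagent.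

Key step: step 6

Assumption: with SiCl4 and the (R,R)-bisphosphoramide the ketene acetal is taken to add to the Re face of the aryl aldehyde, giving the R alcohol; if the sense of induction is the opposite, the (S,S)-catalyst is used and nothing else changes.

## Route

Step 1
Reactants: 1 vanillin; 2 benzyl chloroformate
Product: 3 benzyl (4-formyl-2-methoxyphenyl) carbonate
Conditions: Et3N, CH2Cl2, 0 °C → rt
Reagents that add atoms: none
Why: Acylation of the phenol by the chloroformate (Schotten–Baumann-type carbonate formation); the aldehyde is inert, and the carbonate turns the para oxygen from a strong donor into a weak one, which every later step relies on.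

Step 2
Reactants: 4 tert-butyl acetate
Product: 6 tert-butyl[(1-tert-butoxyethenyl)oxy]dimethylsilane, via lithium enolate of tert-butyl acetate 5 (not isolated)
Conditions: LiN(i-Pr)2 (LDA), THF, −78 °C; then t-BuMe2SiCl, DMPU, −78 °C → rt; distillation
Reagents that add atoms: tert-butyldimethylsilyl chloride (TBSCl), CC(C)(C)[Si](C)(C)Cl
Why: Kinetic deprotonation of the ester and O-silylation of the enolate in the presence of a dipolar cosolvent (silyl ketene acetal formation); tert-butyl acetate does not self-condense at −78 °C.

Step 3
Reactants: 3 benzyl (4-formyl-2-methoxyphenyl) carbonate; 6 tert-butyl[(1-tert-butoxyethenyl)oxy]dimethylsilane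
Product: 8 tert-butyl (R)-3-{4-[(benzyloxycarbonyl)oxy]-3-methoxyphenyl}-3-hydroxypropanoate, via trichlorosilyl aldolate 7 (not isolated)
Conditions: SiCl4 (1.1 equiv), (R,R)-bisphosphoramide (5 mol %; two P(=O) units, each spanning the two NMe groups of (R)-N,N'-dimethyl-1,1'-binaphthyl-2,2'-diamine, joined through MeN(CH2)5NMe), CH2Cl2, −78 °C; then cold sat. aq. NaHCO3
Reagents that add atoms: none
Why: Catalytic enantioselective Mukaiyama aldol addition by Lewis-base activation of SiCl4: the phosphoramide-bound trichlorosilyl cation binds the aldehyde and should expose its Re face to the ketene acetal, which sets the carbinol carbon as R; the silyl group leaves as TBSCl and 7 is hydrolysed on work-up, while the aryl carbonate is not attacked by these non-basic reagents at −78 °C.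

Step 4
Reactants: 8 tert-butyl (R)-3-{4-[(benzyloxycarbonyl)oxy]-3-methoxyphenyl}-3-hydroxypropanoate; 9 3,4,5-trimethoxyphenol
Product: 10 tert-butyl (S)-3-{4-[(benzyloxycarbonyl)oxy]-3-methoxyphenyl}-3-(3,4,5-trimethoxyphenoxy)propanoate
Conditions: PPh3, DIAD (added slowly), toluene, 0 °C → rt
Reagents that add atoms: none
Why: Mitsunobu etherification; the phenol (pKa about 10) is acidic enough, and substitution at the phosphorus-activated benzylic carbon goes with inversion (R to S); the carbonate disfavours ion-pair leakage, and low temperature with slow DIAD addition should hold back dehydration to the cinnamate.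

Step 5
Reactants: 10 tert-butyl (S)-3-{4-[(benzyloxycarbonyl)oxy]-3-methoxyphenyl}-3-(3,4,5-trimethoxyphenoxy)propanoate
Product: 11 (S)-3-{4-[(benzyloxycarbonyl)oxy]-3-methoxyphenyl}-3-(3,4,5-trimethoxyphenoxy)propanoic acid
Conditions: CF3CO2H/CH2Cl2 (1:4), Et3SiH (2.5 equiv), 0 °C; evaporation from toluene
Reagents that add atoms: none
Why: Acidolysis of the tert-butyl ester with Et3SiH as cation scavenger, so that the tert-butyl cation is reduced to isobutane instead of alkylating ring A; the benzyl carbonate and the benzylic C–O bond (its cation is destabilised by the carbonate and by the β-carboxyl group) should tolerate dilute CF3CO2H at 0 °C.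

Step 6
Reactants: 11 (S)-3-{4-[(benzyloxycarbonyl)oxy]-3-methoxyphenyl}-3-(3,4,5-trimethoxyphenoxy)propanoic acid
Product: 13 benzyl {2-methoxy-4-[(2S)-5,6,7-trimethoxy-4-oxochroman-2-yl]phenyl} carbonate, via mixed trifluoroacetic anhydride 12 (not isolated)
Conditions: (CF3CO)2O (1.5 equiv), CH2Cl2, 0 °C → rt; cold aq. NaHCO3 quench
Reagents that add atoms: none
Why: (CF3CO)2O acylates the carboxyl group to give the mixed anhydride 12, whose non-fluorinated acyl carbon is the electrophile and whose trifluoroacetate is the leaving group (possibly through an acylium ion pair). The ortho carbon of ring A, which is ortho to O1 and to one methoxy group and para to another, attacks this carbon, and loss of a proton from the σ-complex gives the aryl ketone and the C4–C4a bond. The closest known reaction type is the intramolecular Friedel–Crafts acylation of 3-aryloxypropanoic acids to chroman-4-ones by way of their mixed trifluoroacetic anhydrides. Ring C closes in a 6-exo-trig mode at the acyl carbon, the attacked C=O staying outside the new ring. No stereocentre is made; C2 is carried through because none of its bonds takes part. Regiochemistry is not an issue, since the two ortho carbons of the 3,4,5-trimethoxyphenoxy ring are related by its mirror plane, and the competing five-membered closure onto C6' of ring B (a 1-indanone) is disfavoured because that carbon has one para-methoxy donor against three oxygen donors on C4a. The selectivity that matters is acylation against ionisation of the benzylic C2–O1 bond: the carbonate on the para oxygen and the electron-poor acyl chain both destabilise a cation at C2, while the phloroglucinol-type ring reacts at or below room temperature without a strong Lewis acid. (CF3CO)2O is kept near stoichiometric and the mixture cold so that C-trifluoroacetylation of ring A does not compete.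

Step 7
Reactants: 13 benzyl {2-methoxy-4-[(2S)-5,6,7-trimethoxy-4-oxochroman-2-yl]phenyl} carbonate
Product: 14 agecorynin E, (2S)-2-(4-hydroxy-3-methoxyphenyl)-5,6,7-trimethoxychroman-4-one
Conditions: H2 (1 atm), Pd/C (5 wt %), EtOAc, rt; stopped when 13 is consumed
Reagents that add atoms: none
Why: Hydrogenolysis of the benzyl C–O bond followed by spontaneous loss of CO2 from the aryl carbonic acid; the neutral, base-free medium avoids E1cB or quinone-methide racemisation of the free 4'-hydroxyflavanone, and a benzyl carbonate should be cleaved much faster than the C2–O1 bond or the aryl ketone is reduced.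

## Compound list

1 | vanillin | COc1cc(C=O)ccc1O | starting material
2 | benzyl chloroformate | O=C(Cl)OCc1ccccc1 | starting material
3 | benzyl (4-formyl-2-methoxyphenyl) carbonate | COc1cc(C=O)ccc1OC(=O)OCc1ccccc1 | intermediate
4 | tert-butyl acetate | CC(=O)OC(C)(C)C | starting material
5 | lithium enolate of tert-butyl acetate (not isolated) | C=C(O[Li])OC(C)(C)C | intermediate
6 | tert-butyl[(1-tert-butoxyethenyl)oxy]dimethylsilane | C=C(OC(C)(C)C)O[Si](C)(C)C(C)(C)C | intermediate
7 | tert-butyl (R)-3-{4-[(benzyloxycarbonyl)oxy]-3-methoxyphenyl}-3-[(trichlorosilyl)oxy]propanoate (not isolated) | COc1cc([C@H](O[Si](Cl)(Cl)Cl)CC(=O)OC(C)(C)C)ccc1OC(=O)OCc1ccccc1 | intermediate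
8 | tert-butyl (R)-3-{4-[(benzyloxycarbonyl)oxy]-3-methoxyphenyl}-3-hydroxypropanoate | COc1cc([C@H](O)CC(=O)OC(C)(C)C)ccc1OC(=O)OCc1ccccc1 | intermediate
9 | 3,4,5-trimethoxyphenol | COc1cc(O)cc(OC)c1OC | starting material
10 | tert-butyl (S)-3-{4-[(benzyloxycarbonyl)oxy]-3-methoxyphenyl}-3-(3,4,5-trimethoxyphenoxy)propanoate | COc1cc([C@@H](Oc2cc(OC)c(OC)c(OC)c2)CC(=O)OC(C)(C)C)ccc1OC(=O)OCc1ccccc1 | intermediate
11 | (S)-3-{4-[(benzyloxycarbonyl)oxy]-3-methoxyphenyl}-3-(3,4,5-trimethoxyphenoxy)propanoic acid | COc1cc([C@@H](Oc2cc(OC)c(OC)c(OC)c2)CC(=O)O)ccc1OC(=O)OCc1ccccc1 | intermediate
12 | (S)-3-{4-[(benzyloxycarbonyl)oxy]-3-methoxyphenyl}-3-(3,4,5-trimethoxyphenoxy)propanoic trifluoroacetic anhydride (not isolated) | COc1cc([C@@H](Oc2cc(OC)c(OC)c(OC)c2)CC(=O)OC(=O)C(F)(F)F)ccc1OC(=O)OCc1ccccc1 | intermediate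
13 | benzyl {2-methoxy-4-[(2S)-5,6,7-trimethoxy-4-oxochroman-2-yl]phenyl} carbonate, (S)-agecorynin E 4'-O-benzyl carbonate | COc1cc([C@@H]2CC(=O)c3c(cc(OC)c(OC)c3OC)O2)ccc1OC(=O)OCc1ccccc1 | intermediate
14 | agecorynin E, (2S)-2-(4-hydroxy-3-methoxyphenyl)-5,6,7-trimethoxychroman-4-one | COc1cc([C@@H]2CC(=O)c3c(cc(OC)c(OC)c3OC)O2)ccc1O | target

## Step count and least certain steps

Total step count: 7. Longest linear sequence: 6 steps (1 → 3 → 8 → 10 → 11 → 13 → 14, steps 1, 3, 4, 5, 6, 7); step 2 is a one-step branch from 4 that joins at step 3.

**Step 6 (key step).** The most likely failures are acid-promoted ionisation of the C2–O1 bond by the CF3CO2H that is set free (loss of the aryloxy group, or its return with racemisation) and C-trifluoroacetylation of ring A before ring closure. The fallback sets out from 11 and returns at 13. The acid is converted under neutral conditions with 1-chloro-N,N,2-trimethylprop-1-en-1-amine (CH2Cl2, 0 °C) into (S)-3-{4-[(benzyloxycarbonyl)oxy]-3-methoxyphenyl}-3-(3,4,5-trimethoxyphenoxy)propanoyl chloride F1. The chloride is then abstracted with AgOTf in the presence of 2,6-di-tert-butyl-4-methylpyridine (CH2Cl2, −78 °C), so the acyl triflate closes onto C4a in a medium that never contains free protic acid or a trifluoroacetylating agent.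

**Step 4.** The most likely failures are dehydration of the activated alcohol to the cinnamate through the acidic α-hydrogens of the ester, and partial loss of configuration by ion-pair substitution at the benzylic carbon. The fallback sets out from 3 and returns at 11, so it also leaves out the ester cleavage of step 5.
- Allylation of 3 with B-allyldiisopinocampheylborane prepared from (−)-α-pinene (Et2O, −78 °C, triethanolamine work-up in place of alkaline peroxide) should give benzyl {4-[(1R)-1-hydroxybut-3-en-1-yl]-2-methoxyphenyl} carbonate F2 by Re-face addition.
- Mitsunobu reaction of this alcohol, which has no acidic α-hydrogen, with 9 (PPh3, DIAD, toluene, 0 °C) gives benzyl {2-methoxy-4-[(1S)-1-(3,4,5-trimethoxyphenoxy)but-3-en-1-yl]phenyl} carbonate F3.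
- Lemieux–Johnson cleavage (OsO4 cat., NaIO4, 2,6-lutidine, dioxane–H2O) gives benzyl {2-methoxy-4-[(1S)-3-oxo-1-(3,4,5-trimethoxyphenoxy)propyl]phenyl} carbonate F4.
- Pinnick oxidation (NaClO2, NaH2PO4, excess 2-methyl-2-butene, t-BuOH–H2O) gives 11.

**Step 3.** The most likely failures are insufficient or reversed facial selectivity in the addition to the aldehyde, and slow turnover that lets an uncatalysed racemic pathway compete. The fallback sets out from 3 and 6 and returns at 8.
- A non-selective Mukaiyama aldol (BF3·OEt2, CH2Cl2, −78 °C) gives racemic tert-butyl 3-{4-[(benzyloxycarbonyl)oxy]-3-methoxyphenyl}-3-hydroxypropanoate F5.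
- Oxidation with 1,1,1-triacetoxy-1,1-dihydro-1,2-benziodoxol-3(1H)-one (CH2Cl2, rt) gives tert-butyl 3-{4-[(benzyloxycarbonyl)oxy]-3-methoxyphenyl}-3-oxopropanoate F6.
- Asymmetric transfer hydrogenation with RuCl[(R,R)-TsDPEN](p-cymene) in HCO2H/Et3N (5:2) is expected, by analogy with aryl alkyl ketones, to deliver the R carbinol 8.

**Step 5.** The most likely failures are alkylation of ring A by the tert-butyl cation if scavenging is incomplete, and acid-induced cleavage of the benzylic C–O bond. The fallback sets out from 10 and returns at 11. It replaces protonolysis by silyl transfer under buffered aprotic conditions: Me3SiOTf and 2,6-lutidine (CH2Cl2, 0 °C) convert the tert-butyl ester, with loss of 2-methylpropene, into trimethylsilyl (S)-3-{4-[(benzyloxycarbonyl)oxy]-3-methoxyphenyl}-3-(3,4,5-trimethoxyphenoxy)propanoate F7. This silyl ester is hydrolysed to 11 on work-up with a pH 4 buffer.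

## Further compounds

F1 | step 6 | (S)-3-{4-[(benzyloxycarbonyl)oxy]-3-methoxyphenyl}-3-(3,4,5-trimethoxyphenoxy)propanoyl chloride | COc1cc([C@@H](Oc2cc(OC)c(OC)c(OC)c2)CC(=O)Cl)ccc1OC(=O)OCc1ccccc1
F2 | step 4 | benzyl {4-[(1R)-1-hydroxybut-3-en-1-yl]-2-methoxyphenyl} carbonate | COc1cc([C@H](O)CC=C)ccc1OC(=O)OCc1ccccc1
F3 | step 4 | benzyl {2-methoxy-4-[(1S)-1-(3,4,5-trimethoxyphenoxy)but-3-en-1-yl]phenyl} carbonate | COc1cc([C@@H](Oc2cc(OC)c(OC)c(OC)c2)CC=C)ccc1OC(=O)OCc1ccccc1
F4 | step 4 | benzyl {2-methoxy-4-[(1S)-3-oxo-1-(3,4,5-trimethoxyphenoxy)propyl]phenyl} carbonate | COc1cc([C@@H](Oc2cc(OC)c(OC)c(OC)c2)CC=O)ccc1OC(=O)OCc1ccccc1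
F5 | step 3 | racemic tert-butyl 3-{4-[(benzyloxycarbonyl)oxy]-3-methoxyphenyl}-3-hydroxypropanoate | COc1cc(C(O)CC(=O)OC(C)(C)C)ccc1OC(=O)OCc1ccccc1
F6 | step 3 | tert-butyl 3-{4-[(benzyloxycarbonyl)oxy]-3-methoxyphenyl}-3-oxopropanoate | COc1cc(C(=O)CC(=O)OC(C)(C)C)ccc1OC(=O)OCc1ccccc1
F7 | step 5 | trimethylsilyl (S)-3-{4-[(benzyloxycarbonyl)oxy]-3-methoxyphenyl}-3-(3,4,5-trimethoxyphenoxy)propanoate | COc1cc([C@@H](Oc2cc(OC)c(OC)c(OC)c2)CC(=O)O[Si](C)(C)C)ccc1OC(=O)OCc1ccccc1
A1 | alternative 1 | (S)-4'-benzyloxy-5-hydroxy-3',6,7-trimethoxyflavanone | COc1cc([C@@H]2CC(=O)c3c(cc(OC)c(OC)c3O)O2)ccc1OCc1ccccc1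
A2 | alternative 1 | (2S)-2-[4-(benzyloxy)-3-methoxyphenyl]-5-(phenylsulfinyl)-2,3-dihydro-4H-pyran-4-one (either configuration at sulfur) | COc1cc([C@@H]2CC(=O)C(S(=O)c3ccccc3)=CO2)ccc1OCc1ccccc1
A3 | alternative 1 | 1,2,3-trimethoxy-1-(trimethylsilyloxy)buta-1,3-diene | C=C(OC)C(OC)=C(OC)O[Si](C)(C)C
A4 | alternative 2 | (2S,4S)-4'-hydroxy-3',4,5,6,7-pentamethoxyflavan | COc1cc([C@@H]2C[C@H](OC)c3c(cc(OC)c(OC)c3OC)O2)ccc1O
A5 | alternative 2 | 2-hydroxy-4,5,6-trimethoxybenzaldehyde | COc1cc(O)c(C=O)c(OC)c1OC
A6 | alternative 2 | 4-vinylguaiacol (2-methoxy-4-vinylphenol) | COc1cc(C=C)ccc1O
A7 | alternative 3 | (S)-4'-O-benzyl agecorynin E | COc1cc([C@@H]2CC(=O)c3c(cc(OC)c(OC)c3OC)O2)ccc1OCc1ccccc1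
A8 | alternative 3 | 3,4,5-trimethoxy-2-(trimethylsilyl)phenyl trifluoromethanesulfonate | COc1cc(OS(=O)(=O)C(F)(F)F)c([Si](C)(C)C)c(OC)c1OC
A9 | alternative 3 | methyl (S)-3-[4-(benzyloxy)-3-methoxyphenyl]-3-hydroxypropanoate | COc1cc([C@@H](O)CC(=O)OC)ccc1OCc1ccccc1
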